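**Retrosynthetic overview**

1. The strategy rests on C2 of quinone ring B, the methoxy-bearing carbon between the C1 carbonyl and C3–H. It is a single carbon that can be inserted into the C1–C2 bond of a 1-indanone whose ketone (future C1) already sits peri to the aryl-bearing carbon (future C8) of ring A.
2. Target 13 ⇐ oxidation at C4 of 2-methoxy-1-naphthol 12 ⇐ exchange of Br for OMe at C2 of bromonaphthol 11.
3. 11 ⇐ dibromocarbene (from bromoform 8) plus silyl enol ether 7 of 7-aryl-5-methoxy-1-indanone 6. This forms C1–C2 and C2–C3 and turns the five-membered ring into six-membered ring B.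
4. 6 ⇐ Suzuki coupling of triflate 4 with boronic acid 5; 4 ⇐ peri-selective demethylation and triflation of 5,7-dimethoxy-1-indanone 2 ⇐ Friedel–Crafts closure of the symmetric acid 1, which has no regiochemical choice.
5. Ring order: ring A (bought) → five-membered ring (step 1) → ring C attached (step 4) → ring B by one-carbon expansion (step 6) → quinone (step 8).

Key step: step 6

Remark: the target is achiral, so no stereocontrol is needed; the chiral intermediates 9, F1 and F2 are racemic.

**Route**

Step 1
Reactants: 1 3-(3,5-dimethoxyphenyl)propanoic acid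
Product: 2 5,7-dimethoxy-2,3-dihydro-1H-inden-1-one (5,7-dimethoxy-1-indanone)
Conditions: MeSO3H (neat), 90 °C
Reagents that add atoms: none
Why: Intramolecular Friedel–Crafts acylation; the two positions ortho to the side chain are equivalent and each is activated ortho/para by the methoxy groups, so only one indanone can form.

Step 2
Reactants: 2 5,7-dimethoxy-1-indanone
Product: 3 7-hydroxy-5-methoxy-2,3-dihydro-1H-inden-1-one
Conditions: BCl3 (1 M in CH2Cl2, 1.5 equiv), CH2Cl2, −78 °C → 0 °C; H2O quench
Reagents that add atoms: none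
Why: Chelation-controlled aryl methyl ether cleavage; boron bridges the C1 carbonyl and the peri C7 methoxy oxygen, so chloride removes only that methyl group and the C5 methoxy group is left intact.

Step 3
Reactants: 3 7-hydroxy-5-methoxy-1-indanone
Product: 4 6-methoxy-3-oxo-2,3-dihydro-1H-inden-4-yl trifluoromethanesulfonate (the C7 triflate of 5-methoxy-1-indanone)
Conditions: Tf2O, pyridine, CH2Cl2, 0 °C → rt
Reagents that add atoms: trifluoromethanesulfonic anhydride (Tf2O), O=S(=O)(OS(=O)(=O)C(F)(F)F)C(F)(F)F
Why: O-sulfonylation of the phenol with triflic anhydride and pyridine should give the aryl triflate needed as the cross-coupling handle.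

Step 4
Reactants: 4 the C7 triflate of 5-methoxy-1-indanone; 5 3,4-dimethoxyphenylboronic acid
Product: 6 7-(3,4-dimethoxyphenyl)-5-methoxy-2,3-dihydro-1H-inden-1-one
Conditions: Pd(PPh3)4 (5 mol %), K3PO4, 1,4-dioxane/H2O, 85 °C
Reagents that add atoms: none
Why: Suzuki–Miyaura coupling; the triflate ortho to the electron-withdrawing ketone should add readily to zerovalent palladium, and the unhindered boronic acid places ring C on C7 without ambiguity.

Step 5
Reactants: 6 7-(3,4-dimethoxyphenyl)-5-methoxy-1-indanone
Product: 7 4-(3,4-dimethoxyphenyl)-6-methoxy-3-(trimethylsilyloxy)-1H-indene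
Conditions: TMSOTf, Et3N, CH2Cl2, 0 °C; dilution with pentane, filtration, used crude
Reagents that add atoms: trimethylsilyl trifluoromethanesulfonate (TMSOTf), C[Si](C)(C)OS(=O)(=O)C(F)(F)F
Why: Soft enolization and O-silylation of an aryl ketone that has a single enolizable position (C2), so only one silyl enol ether can form.

Step 6
Reactants: 7 4-(3,4-dimethoxyphenyl)-6-methoxy-3-(trimethylsilyloxy)-1H-indene; 8 bromoform
Product: 11 2-bromo-8-(3,4-dimethoxyphenyl)-6-methoxynaphthalen-1-ol, via siloxy dibromocyclopropane 9 (not isolated), via 2-bromo-4H-naphthalen-1-one 10 (not isolated)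
Conditions: KOtBu (1.6 equiv), 8 (1.5 equiv) added slowly, hexane/toluene, −30 °C → rt; then 1 M HCl
Reagents that add atoms: none
Why: Dibromocarbene, formed from 8 by α-elimination with KOtBu, adds in a concerted [2+1] cheletropic step to the electron-rich enol ether double bond of 7 and closes the three-membered ring of the cis-fused siloxy dibromocyclopropane 9. On warming, 9 undergoes the thermally allowed two-electron disrotatory cyclopropyl-to-allyl opening with loss of the endo bromide, pushed by the siloxy oxygen lone pair; this breaks the old bond between the carbinol carbon and the former C2 of the indanone, so the six-membered ring arises by expansion of the five-membered ring and not by a cyclization, and loss of the silyl group gives dienone 10. Tautomerization of 10 to the aromatic naphthol 11 drives the sequence. The closest known reaction type is the dihalocarbene ring expansion of cyclic silyl enol ethers, which turns 1-indanone silyl enol ethers into 2-halo-1-naphthols. No stereocenter remains in 11; the two transient stereocenters of 9 are fixed cis by the ring fusion and vanish on opening. The step needs chemoselectivity for the enol ether over the methoxyarenes and a single site of insertion: the electrophilic carbene prefers the much more nucleophilic enol ether π bond, and because C2 of the indanone is its only enolizable carbon the new carbon can only land between C1 and C3 of the naphthol, carrying bromine where the methoxy group is needed.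

Step 7
Reactants: 11 2-bromo-8-(3,4-dimethoxyphenyl)-6-methoxynaphthalen-1-ol
Product: 12 8-(3,4-dimethoxyphenyl)-2,6-dimethoxynaphthalen-1-ol
Conditions: NaOMe (5 equiv), CuI (20 mol %), MeOH/DMF, 110 °C, argon; then dilute HCl
Reagents that add atoms: sodium methoxide (NaOMe), C[O-].[Na+]
Why: Ullmann-type methoxylation, in which monovalent copper activates the C2–Br bond of the naphtholate and methoxide is delivered strictly ipso, a reaction established for ortho-bromophenols.

Step 8
Reactants: 12 8-(3,4-dimethoxyphenyl)-2,6-dimethoxynaphthalen-1-ol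
Product: 13 8-(3,4-dimethoxyphenyl)-2,6-dimethoxynaphthalene-1,4-dione (target)
Conditions: (KO3S)2NO (Fremy's salt, 2.5 equiv), KH2PO4, acetone/H2O, rt
Reagents that add atoms: potassium nitrosodisulfonate (Fremy's salt, (KO3S)2NO), [K+].[K+].[O]N(S(=O)(=O)[O-])S(=O)(=O)[O-]
Why: Teuber oxidation; one equivalent of the nitroxyl radical removes the phenolic hydrogen, a second couples at the free para position C4, and loss of imidodisulfonate gives the para-quinone, the ortho position C2 being blocked by the methoxy group.

**Compound list**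

1 | 3-(3,5-dimethoxyphenyl)propanoic acid | COc1cc(CCC(=O)O)cc(OC)c1 | starting material
2 | 5,7-dimethoxy-2,3-dihydro-1H-inden-1-one | COc1cc2c(c(OC)c1)C(=O)CC2 | intermediate
3 | 7-hydroxy-5-methoxy-2,3-dihydro-1H-inden-1-one | COc1cc(O)c2c(c1)CCC2=O | intermediate
4 | 6-methoxy-3-oxo-2,3-dihydro-1H-inden-4-yl trifluoromethanesulfonate | COc1cc(OS(=O)(=O)C(F)(F)F)c2c(c1)CCC2=O | intermediate
5 | 3,4-dimethoxyphenylboronic acid | COc1ccc(B(O)O)cc1OC | starting material
6 | 7-(3,4-dimethoxyphenyl)-5-methoxy-2,3-dihydro-1H-inden-1-one | COc1cc2c(c(-c3ccc(OC)c(OC)c3)c1)C(=O)CC2 | intermediate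
7 | 4-(3,4-dimethoxyphenyl)-6-methoxy-3-(trimethylsilyloxy)-1H-indene | COc1cc2c(c(-c3ccc(OC)c(OC)c3)c1)C(O[Si](C)(C)C)=CC2 | intermediate
8 | bromoform | BrC(Br)Br | starting material
9 | 1,1-dibromo-2-(3,4-dimethoxyphenyl)-4-methoxy-1a-(trimethylsilyloxy)-1,1a,6,6a-tetrahydrocyclopropa[a]indene (racemic, cis-fused; one enantiomer drawn) | COc1cc2c(c(-c3ccc(OC)c(OC)c3)c1)[C@@]1(O[Si](C)(C)C)[C@@H](C2)C1(Br)Br | intermediate
10 | 2-bromo-8-(3,4-dimethoxyphenyl)-6-methoxynaphthalen-1(4H)-one | COc1cc2c(c(-c3ccc(OC)c(OC)c3)c1)C(=O)C(Br)=CC2 | intermediate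
11 | 2-bromo-8-(3,4-dimethoxyphenyl)-6-methoxynaphthalen-1-ol | COc1cc2ccc(Br)c(O)c2c(-c2ccc(OC)c(OC)c2)c1 | intermediate
12 | 8-(3,4-dimethoxyphenyl)-2,6-dimethoxynaphthalen-1-ol | COc1cc2ccc(OC)c(O)c2c(-c2ccc(OC)c(OC)c2)c1 | intermediate
13 | 8-(3,4-dimethoxyphenyl)-2,6-dimethoxynaphthalene-1,4-dione | COC1=CC(=O)c2cc(OC)cc(-c3ccc(OC)c(OC)c3)c2C1=O | target

**Step count**

Total: 8 steps. Longest linear sequence: 8 steps (1 → 13); 5 and 8 are bought.

**Steps most likely to fail**

Step 6. tert-Butoxide may strip the silyl group from 7 before the carbene is captured, which would return ketone 6. Alternatively, a naphtholate released by early ring opening may be attacked by carbene that is still present. The fallback keeps the one-carbon expansion but uses a halogen-free carbenoid and adds bromine afterwards.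
- Setting out from 7, Et2Zn and CH2I2 in CH2Cl2 at 0 °C (Simmons–Smith cyclopropanation) should give 2-(3,4-dimethoxyphenyl)-4-methoxy-1a-(trimethylsilyloxy)-1,1a,6,6a-tetrahydrocyclopropa[a]indene F1.
- FeCl3 in DMF at 0 °C should open the internal cyclopropane bond oxidatively (Ito–Saegusa ring expansion) to 3-chloro-8-(3,4-dimethoxyphenyl)-6-methoxy-3,4-dihydronaphthalen-1(2H)-one F2.
- NaOAc in hot MeOH should eliminate HCl, and aromatization should give 8-(3,4-dimethoxyphenyl)-6-methoxynaphthalen-1-ol F3.
- NBS with catalytic iPr2NH in CH2Cl2 (amine-directed ortho-bromination of a phenol) should then brominate C2, and the route is rejoined at 11.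

Step 7. Reductive loss of bromine and oxidative coupling of the electron-rich naphtholate may compete under the hot copper conditions. The fallback reverses the order of oxidation and substitution, so that the bromide is displaced from an electron-poor quinone rather than from the arene.
- Setting out from 11, (KO3S)2NO in buffered acetone/H2O should oxidize C4 to give 2-bromo-8-(3,4-dimethoxyphenyl)-6-methoxynaphthalene-1,4-dione F4.
- NaOMe in MeOH at 0 °C should replace the vinylic bromide by addition–elimination at C2, and the route is rejoined at 13, with steps 7 and 8 both replaced.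

Step 8. The electron-rich naphthol may be over-oxidized, or the radical may attack C2 with loss of methanol and lead to the ortho-quinone. The fallback introduces the C4 heteroatom as nitrogen by electrophilic substitution.
- Setting out from 12, coupling at the free para position with 4-sulfobenzenediazonium chloride (from sulfanilic acid, NaNO2 and HCl; then aqueous NaOH, 0 °C) should give 4-{(E)-[5-(3,4-dimethoxyphenyl)-4-hydroxy-3,7-dimethoxynaphthalen-1-yl]diazenyl}benzenesulfonic acid F5.
- Aqueous Na2S2O4 should cleave the azo bond to 4-amino-8-(3,4-dimethoxyphenyl)-2,6-dimethoxynaphthalen-1-ol F6.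
- FeCl3 in aqueous HCl should oxidize F6 to 8-(3,4-dimethoxyphenyl)-4-imino-2,6-dimethoxynaphthalen-1(4H)-one F7, which should hydrolyse in the same acidic medium, and the route is rejoined at 13.

**Further compounds**

F1 | step 6 | 2-(3,4-dimethoxyphenyl)-4-methoxy-1a-(trimethylsilyloxy)-1,1a,6,6a-tetrahydrocyclopropa[a]indene (racemic, cis-fused; one enantiomer drawn) | COc1cc2c(c(-c3ccc(OC)c(OC)c3)c1)[C@@]1(O[Si](C)(C)C)[C@@H](C2)C1
F2 | step 6 | 3-chloro-8-(3,4-dimethoxyphenyl)-6-methoxy-3,4-dihydronaphthalen-1(2H)-one (racemic) | COc1cc2c(c(-c3ccc(OC)c(OC)c3)c1)C(=O)CC(Cl)C2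
F3 | step 6 | 8-(3,4-dimethoxyphenyl)-6-methoxynaphthalen-1-ol | COc1cc2cccc(O)c2c(-c2ccc(OC)c(OC)c2)c1
F4 | step 7 | 2-bromo-8-(3,4-dimethoxyphenyl)-6-methoxynaphthalene-1,4-dione | COc1cc2c(c(-c3ccc(OC)c(OC)c3)c1)C(=O)C(Br)=CC2=O
F5 | step 8 | 4-{(E)-[5-(3,4-dimethoxyphenyl)-4-hydroxy-3,7-dimethoxynaphthalen-1-yl]diazenyl}benzenesulfonic acid | COc1cc2c(/N=N/c3ccc(S(=O)(=O)O)cc3)cc(OC)c(O)c2c(-c2ccc(OC)c(OC)c2)c1
F6 | step 8 | 4-amino-8-(3,4-dimethoxyphenyl)-2,6-dimethoxynaphthalen-1-ol | COc1cc2c(N)cc(OC)c(O)c2c(-c2ccc(OC)c(OC)c2)c1
F7 | step 8 | 8-(3,4-dimethoxyphenyl)-4-imino-2,6-dimethoxynaphthalen-1(4H)-one | COC1=CC(=N)c2cc(OC)cc(-c3ccc(OC)c(OC)c3)c2C1=O
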